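**Retrosynthetic overview**
- The target comes from its bis-TBS ether by buffered fluoride desilylation; the B ring is bought as 3,5-dihydroxybenzaldehyde.
- Rings C and A are closed together from an acyclic (S)-δ-hydroxy triketide-type tert-butyl ester. Acid closes the dihydropyranone (O1–C8a), then thermal loss of t-BuOH gives an acylketene that closes C4a–C5 to the phloroglucinol ring.
- The farnesyl group sits on the future C6 and the ring oxygen is fixed before the A ring exists, so no 6-/8-isomer question arises.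
- The acyclic precursor comes from Claisen-type ring-opening of (S)-6-aryl-4-methoxy-5,6-dihydropyran-2-one by the γ-dianion of tert-butyl 2-farnesylacetoacetate.
- The lactone (the only stereocentre, C2) comes from a catalytic asymmetric formal hetero-Diels–Alder of the silylated aldehyde with Brassard's diene. Ring order: B (bought), temporary δ-lactone (opened again), then C and A in one operation.

Assumption: the (S)-BINOL–Ti(IV) catalyst in step 3 is taken to give Si-face attack on the aldehyde (the (S)-lactone), by analogy with other BINOL–Ti additions to aryl aldehydes; if the sense is opposite, (R)-BINOL is used.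

Abbreviations: TBS = tert-butyldimethylsilyl; farnesyl = (2E,6E)-3,7,11-trimethyldodeca-2,6,10-trien-1-yl. The target is the (2S)-flavanone.

**Step 1**
Reactants: 1 3,5-dihydroxybenzaldehyde
Product: 2 3,5-bis(tert-butyldimethylsilyloxy)benzaldehyde
Conditions: TBSCl (2.3 equiv), imidazole, DMF, 0 °C → rt
Reagents that add atoms: tert-butyldimethylsilyl chloride, CC(C)(C)[Si](C)(C)Cl
Why: Standard imidazole-promoted O-silylation of both phenols (silyl ether protection) masks the acidic OH groups for the enolate chemistry and is removable with fluoride at the end.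

**Step 2**
Reactants: 3 methyl (E)-3-methoxybut-2-enoate
Product: 5 (E)-1,3-dimethoxy-1-(trimethylsilyloxy)buta-1,3-diene (Brassard's diene), via lithium dienolate 4 (not isolated)
Conditions: LDA, THF, −78 °C; then TMSCl, −78 °C → rt; distil
Reagents that add atoms: chlorotrimethylsilane, C[Si](C)(C)Cl
Why: Kinetic γ-deprotonation of the vinylogous ester and O-silylation of the dienolate (silyl ketene acetal formation) is the standard preparation of Brassard's diene.

**Step 3**
Reactants: 2 3,5-bis(tert-butyldimethylsilyloxy)benzaldehyde; 5 Brassard's diene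
Product: 7 (6S)-6-[3,5-bis(tert-butyldimethylsilyloxy)phenyl]-4-methoxy-5,6-dihydro-2H-pyran-2-one, via silyl aldol adduct 6 (not isolated)
Conditions: (S)-BINOL/Ti(OiPr)4 (10 mol%), 4 Å MS, toluene, 0 °C; then TFA (cat.), CH2Cl2, 0 °C, aqueous work-up
Reagents that add atoms: none
Why: BINOL–Ti(IV)-catalysed vinylogous Mukaiyama aldol of Brassard's diene followed by acid-induced lactonisation (formal asymmetric hetero-Diels–Alder reaction) is an established route to 6-aryl-4-methoxy-5,6-dihydropyran-2-ones in high ee, and the catalyst-controlled Si-face addition to the aldehyde sets the future C2 as (S).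

**Step 4**
Reactants: 8 tert-butyl acetoacetate (1.5 equiv); 9 (2E,6E)-farnesyl bromide
Product: 10 tert-butyl (4E,8E)-2-acetyl-5,9,13-trimethyltetradeca-4,8,12-trienoate (racemic)
Conditions: K2CO3, acetone, reflux
Reagents that add atoms: none
Why: Classical acetoacetic ester C-alkylation (SN2 at the primary allylic bromide with retention of the E geometry), with excess keto ester suppressing dialkylation; the new α-centre is racemic and is destroyed in step 6.

**Step 5**
Reactants: 10 tert-butyl 2-farnesylacetoacetate (2.2 equiv); 7 (6S)-lactone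
Product: 12 tert-butyl (6E,9S)-9-[3,5-bis(tert-butyldimethylsilyloxy)phenyl]-9-hydroxy-7-methoxy-3,5-dioxo-2-farnesylnon-6-enoate (C2 epimers; used crude), via dilithium dianion 11 (not isolated)
Conditions: LDA (4.5 equiv), THF, −78 → 0 °C; then 7, −78 °C; AcOH quench at −78 °C, pH 7 work-up
Reagents that add atoms: none
Why: Huckin–Weiler dianion chemistry, in which the γ-carbanion attacks the lactone carbonyl (Claisen-type acylation with a lactone as acyl donor) and the lactolate collapses to the open-chain δ-hydroxy vinylogous ester, which is shielded from over-addition as its enolate; the carbinol C–O bond is not touched, so the (S) centre is retained.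

**Step 6**
Reactants: 12 acyclic δ-hydroxy triketide tert-butyl ester
Product: 15 (2S)-2-[3,5-bis(tert-butyldimethylsilyloxy)phenyl]-5,7-dihydroxy-6-farnesylchroman-4-one, via dihydropyranone keto ester 13 (not isolated), via acylketene 14 (not isolated)
Conditions: CSA (5 mol%), wet CH2Cl2, rt; then 2,6-lutidine (10 mol%), solvent swap to xylenes (0.01 M), 138 °C, N2 sweep
Reagents that add atoms: none
Why: Proposed new method: acid-catalysed hemiketalisation of the δ-hydroxyl onto the C5 ketone of 12 with net loss of methanol (a Stork–Danheiser-type transposition of the vinylogous ester, as in δ-hydroxy-β-diketone to dihydropyranone cyclodehydrations) closes the C ring with the O–C2 bond intact; after the acid is neutralised and the methanol removed, thermal loss of t-BuOH from the β-keto tert-butyl ester (Witzeman-type acylketene generation) gives an α-oxoketene whose enol is a dienylketene that undergoes 6π-electrocyclisation onto the vinylogous-ester α-carbon and tautomerises to the phloroglucinol A ring, the closest known reactions being the final electrocyclisation of the Danheiser benzannulation and Harris-type Claisen cyclisations of triketo esters to acylphloroglucinols; the farnesyl group is already on the carbon that becomes C6 and the ring oxygen is already placed, so only the 6-farnesyl isomer can form, and no strong base is present to open the ring at C2.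

**Step 7**
Reactants: 15 bis-TBS flavanone
Product: 16 (2S)-2-(3,5-dihydroxyphenyl)-5,7-dihydroxy-6-[(2E,6E)-3,7,11-trimethyldodeca-2,6,10-trienyl]chroman-4-one (target)
Conditions: TBAF/AcOH (1:1, 2.5 equiv), THF, 0 °C
Reagents that add atoms: none
Why: Fluoride-mediated cleavage of the aryl silyl ethers under acetic acid buffering leaves the farnesyl chain untouched and avoids the basic conditions that would open the flavanone to the chalcone and racemise C2.

**Compound list**
1 | 3,5-dihydroxybenzaldehyde | O=Cc1cc(O)cc(O)c1 | starting material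
2 | 3,5-bis(tert-butyldimethylsilyloxy)benzaldehyde | O=Cc1cc(O[Si](C)(C)C(C)(C)C)cc(O[Si](C)(C)C(C)(C)C)c1 | intermediate
3 | methyl (E)-3-methoxybut-2-enoate | CO/C(C)=C/C(=O)OC | starting material
4 | lithium 1,3-dimethoxybuta-1,3-dien-1-olate (lithium dienolate of 3) | [Li+].C=C(OC)C=C([O-])OC | intermediate (not isolated)
5 | (E)-1,3-dimethoxy-1-(trimethylsilyloxy)buta-1,3-diene (Brassard's diene) | C=C(OC)/C=C(/O[Si](C)(C)C)OC | intermediate
6 | methyl (2E,5S)-5-[3,5-bis(TBS-oxy)phenyl]-3-methoxy-5-(trimethylsilyloxy)pent-2-enoate | COC(=O)/C=C(/OC)C[C@H](O[Si](C)(C)C)c1cc(O[Si](C)(C)C(C)(C)C)cc(O[Si](C)(C)C(C)(C)C)c1 | intermediate (not isolated)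
7 | (6S)-6-[3,5-bis(TBS-oxy)phenyl]-4-methoxy-5,6-dihydro-2H-pyran-2-one | COC1=CC(=O)O[C@H](c2cc(O[Si](C)(C)C(C)(C)C)cc(O[Si](C)(C)C(C)(C)C)c2)C1 | intermediate
8 | tert-butyl acetoacetate | CC(=O)CC(=O)OC(C)(C)C | starting material
9 | (2E,6E)-farnesyl bromide | CC(C)=CCC/C(C)=C/CC/C(C)=C/CBr | starting material
10 | tert-butyl (4E,8E)-2-acetyl-5,9,13-trimethyltetradeca-4,8,12-trienoate (racemic) | CC(C)=CCC/C(C)=C/CC/C(C)=C/CC(C(C)=O)C(=O)OC(C)(C)C | intermediate
11 | dilithium dianion (bis-enolate) of 10 | CC(C)=CCC/C(C)=C/CC/C(C)=C/CC(C(=C)[O-])=C([O-])OC(C)(C)C.[Li+].[Li+] | intermediate (not isolated)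
12 | tert-butyl (6E,9S)-9-[3,5-bis(TBS-oxy)phenyl]-9-hydroxy-7-methoxy-3,5-dioxo-2-farnesylnon-6-enoate (C2 epimers) | CC(C)=CCC/C(C)=C/CC/C(C)=C/CC(C(=O)OC(C)(C)C)C(=O)CC(=O)/C=C(/OC)C[C@H](O)c1cc(O[Si](C)(C)C(C)(C)C)cc(O[Si](C)(C)C(C)(C)C)c1 | intermediate
13 | tert-butyl 4-{(2S)-2-[3,5-bis(TBS-oxy)phenyl]-4-oxo-3,4-dihydro-2H-pyran-6-yl}-3-oxo-2-farnesylbutanoate (C2 epimers) | CC(C)=CCC/C(C)=C/CC/C(C)=C/CC(C(=O)OC(C)(C)C)C(=O)CC1=CC(=O)C[C@@H](c2cc(O[Si](C)(C)C(C)(C)C)cc(O[Si](C)(C)C(C)(C)C)c2)O1 | intermediate (not isolated)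
14 | (2S)-2-[3,5-bis(TBS-oxy)phenyl]-6-(3-farnesyl-2,4-dioxobut-3-en-1-yl)-2,3-dihydro-4H-pyran-4-one (acylketene) | CC(C)=CCC/C(C)=C/CC/C(C)=C/CC(=C=O)C(=O)CC1=CC(=O)C[C@@H](c2cc(O[Si](C)(C)C(C)(C)C)cc(O[Si](C)(C)C(C)(C)C)c2)O1 | intermediate (not isolated)
15 | (2S)-2-[3,5-bis(TBS-oxy)phenyl]-5,7-dihydroxy-6-farnesylchroman-4-one | CC(C)=CCC/C(C)=C/CC/C(C)=C/Cc1c(O)cc2c(c1O)C(=O)C[C@@H](c1cc(O[Si](C)(C)C(C)(C)C)cc(O[Si](C)(C)C(C)(C)C)c1)O2 | intermediate
16 | (2S)-2-(3,5-dihydroxyphenyl)-5,7-dihydroxy-6-farnesylchroman-4-one | CC(C)=CCC/C(C)=C/CC/C(C)=C/Cc1c(O)cc2c(c1O)C(=O)C[C@@H](c1cc(O)cc(O)c1)O2 | target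

**Totals**
Total steps: 7. Longest linear sequence: 5 steps (steps 1, 3, 5, 6, 7; the branch through step 2 is equally long).

**Steps most likely to fail, with fallbacks**

Step 6 (most at risk). At the acid stage the 1,3,5-tricarbonyl array of 12 could close to a γ-pyrone instead of the dihydropyranone. At the thermal stage the α-substituted tert-butyl ester may release the ketene slowly, or the ketene may be captured by alcohol or by another molecule before it cyclises. The fallback sets out from lactone 7 and bromide 9, comes back at 15, and replaces the thermal ketene closure by a stepwise ionic Claisen on a methyl ester. Methyl acetoacetate is alkylated with 9 (K2CO3, acetone) to give methyl 2-farnesylacetoacetate F9. Its dilithium dianion F10 opens 7 as in step 5 to give the methyl ester triketide F11. CSA in CH2Cl2 closes the C ring to the isolated dihydropyranone methyl ester F12. DBU in dry toluene at 60 °C then drives a Dieckmann-type Claisen cyclisation of the extended enolate onto the methyl ester, giving 15 after acidic work-up. C2 integrity must be checked by chiral HPLC because base is present.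

Step 5. The dianion is a strong base and may deprotonate 7 at its ring CH2, which opens the lactone by E1cB to a dienoic acid (the known base sensitivity of this lactone class). The vinylogous-carbonate carbonyl may also be too unreactive. The fallback sets out from 7, comes back at 12, and uses an acyclic acyl donor without a lactone leaving group. Lactone 7 is opened with Me(MeO)NH·HCl/AlMe3 to the hydroxy Weinreb amide F6, which is silylated (TESCl, imidazole) to the TES ether F7. Dianion 11 is acylated by F7 through a stable chelated adduct to give the TES-protected triketide F8. The acid stage of step 6, run with a little methanol, cleaves the TES ether to 12 in situ and the route continues unchanged.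

Step 3. The bulky bis-silyloxy aldehyde may give low ee or poor conversion with the Ti–BINOL system. The fallback sets out from 2, comes back at 7, and builds the lactone by a dioxinone vinylogous aldol and acylketene lactonisation. Commercial 2,2,6-trimethyl-4H-1,3-dioxin-4-one is converted (LDA, TMSCl) into its silyl dienolate F1. F1 adds to 2 under Cu(I) fluoride/Tol-BINAP catalysis (ligand antipode chosen for the S carbinol) to give the aldol silyl ether F2, and acidic work-up gives the hydroxy dioxinone F3. Heating F3 in toluene at 110 °C expels acetone, and the hydroxy acylketene F4 so formed is captured by its own hydroxyl to give the pyran-2,4-dione F5. O-methylation (Me2SO4, K2CO3, acetone) gives 7.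

**Further compounds**
F1 | step 3 | 2,2-dimethyl-6-methylidene-4-(trimethylsilyloxy)-6H-1,3-dioxine (dioxinone silyl dienolate) | C=C1C=C(O[Si](C)(C)C)OC(C)(C)O1
F2 | step 3 | 6-{(2S)-2-[3,5-bis(TBS-oxy)phenyl]-2-(trimethylsilyloxy)ethyl}-2,2-dimethyl-4H-1,3-dioxin-4-one | CC1(C)OC(C[C@H](O[Si](C)(C)C)c2cc(O[Si](C)(C)C(C)(C)C)cc(O[Si](C)(C)C(C)(C)C)c2)=CC(=O)O1
F3 | step 3 | 6-{(2S)-2-[3,5-bis(TBS-oxy)phenyl]-2-hydroxyethyl}-2,2-dimethyl-4H-1,3-dioxin-4-one | CC1(C)OC(C[C@H](O)c2cc(O[Si](C)(C)C(C)(C)C)cc(O[Si](C)(C)C(C)(C)C)c2)=CC(=O)O1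
F4 | step 3 | (5S)-5-[3,5-bis(TBS-oxy)phenyl]-5-hydroxy-3-oxopent-1-en-1-one (acylketene) | O=C=CC(=O)C[C@H](O)c1cc(O[Si](C)(C)C(C)(C)C)cc(O[Si](C)(C)C(C)(C)C)c1
F5 | step 3 | (6S)-6-[3,5-bis(TBS-oxy)phenyl]dihydro-2H-pyran-2,4(3H)-dione | O=C1CC(=O)O[C@H](c2cc(O[Si](C)(C)C(C)(C)C)cc(O[Si](C)(C)C(C)(C)C)c2)C1
F6 | step 5 | (2E,5S)-5-[3,5-bis(TBS-oxy)phenyl]-5-hydroxy-N,3-dimethoxy-N-methylpent-2-enamide | CON(C)C(=O)/C=C(/OC)C[C@H](O)c1cc(O[Si](C)(C)C(C)(C)C)cc(O[Si](C)(C)C(C)(C)C)c1
F7 | step 5 | (2E,5S)-5-[3,5-bis(TBS-oxy)phenyl]-N,3-dimethoxy-N-methyl-5-(triethylsilyloxy)pent-2-enamide | CON(C)C(=O)/C=C(/OC)C[C@H](O[Si](CC)(CC)CC)c1cc(O[Si](C)(C)C(C)(C)C)cc(O[Si](C)(C)C(C)(C)C)c1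
F8 | step 5 | tert-butyl (6E,9S)-9-[3,5-bis(TBS-oxy)phenyl]-7-methoxy-3,5-dioxo-2-farnesyl-9-(triethylsilyloxy)non-6-enoate | CC(C)=CCC/C(C)=C/CC/C(C)=C/CC(C(=O)OC(C)(C)C)C(=O)CC(=O)/C=C(/OC)C[C@H](O[Si](CC)(CC)CC)c1cc(O[Si](C)(C)C(C)(C)C)cc(O[Si](C)(C)C(C)(C)C)c1
F9 | step 6 | methyl (4E,8E)-2-acetyl-5,9,13-trimethyltetradeca-4,8,12-trienoate | CC(C)=CCC/C(C)=C/CC/C(C)=C/CC(C(C)=O)C(=O)OC
F10 | step 6 | dilithium dianion (bis-enolate) of F9 | CC(C)=CCC/C(C)=C/CC/C(C)=C/CC(C(=C)[O-])=C([O-])OC.[Li+].[Li+]
F11 | step 6 | methyl (6E,9S)-9-[3,5-bis(TBS-oxy)phenyl]-9-hydroxy-7-methoxy-3,5-dioxo-2-farnesylnon-6-enoate | CC(C)=CCC/C(C)=C/CC/C(C)=C/CC(C(=O)OC)C(=O)CC(=O)/C=C(/OC)C[C@H](O)c1cc(O[Si](C)(C)C(C)(C)C)cc(O[Si](C)(C)C(C)(C)C)c1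
F12 | step 6 | methyl 4-{(2S)-2-[3,5-bis(TBS-oxy)phenyl]-4-oxo-3,4-dihydro-2H-pyran-6-yl}-3-oxo-2-farnesylbutanoate | CC(C)=CCC/C(C)=C/CC/C(C)=C/CC(C(=O)OC)C(=O)CC1=CC(=O)C[C@@H](c2cc(O[Si](C)(C)C(C)(C)C)cc(O[Si](C)(C)C(C)(C)C)c2)O1
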